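## Retrosynthetic overview

1. The C1 acid comes from a primary alcohol. The C11–C12 bond comes from a Wittig union of a C11 allylic phosphonium salt (fragment 1, the dioxane half) with an epoxy aldehyde (fragment 2), followed by diimide reduction of only the new disubstituted alkene.
2. Fragment 2: the cyclohexane ring is bought as β-cyclocitral; its oxirane is closed first, by catalytic asymmetric epoxidation of β-cyclogeraniol.
3. Fragment 1: the 1,2-dioxane is closed by an organocatalytic, desymmetrizing intramolecular peroxy-Michael addition of an achiral tertiary hydroperoxide that carries two identical (E)-2-methyl-enoate arms. One arm becomes C1–C5 and sets C2, C3 and C6; the untouched arm is already C7–C11 with the E-alkene.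
4. The hydroperoxide is made from ethyl acetate and two butenyl Grignard units, then ozonolysis/Wittig and perhydrolysis.
5. Ring order: the oxirane (fragment 2) and the 1,2-dioxane (fragment 1) are made independently before the union; no ring is formed afterwards.

Assumption: the target is read exactly as drawn, (2R)-2-[(3R,6R)-6-methyl-6-[(3E)-4-methyl-6-[(1S,6R)-2,2,6-trimethyl-7-oxabicyclo[4.1.0]heptan-1-yl]hex-3-en-1-yl]-1,2-dioxan-3-yl]propanoic acid. Chain locants C1 (CO2H) to C12 (the CH2 on the oxirane carbon) are used below.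

## Route

Step 1
Reactants: 1 ethyl acetate; 2 but-3-en-1-ylmagnesium bromide (2.2 equiv)
Product: 4 5-methylnona-1,8-dien-5-ol, via hex-5-en-2-one 3 (not isolated)
Conditions: THF, 0 °C → rt; aq. NH4Cl
Reagents that add atoms: none
Why: Double Grignard addition to an ester (ketone 3 reacts faster than 1) gives the achiral, symmetric tertiary carbinol that already holds C6, its methyl and both CH2CH2 arms.

Step 2
Reactants: 4 5-methylnona-1,8-dien-5-ol; 5 methyl 2-(triphenyl-λ5-phosphanylidene)propanoate (2.5 equiv)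
Product: 7 dimethyl (2E,9E)-6-hydroxy-2,6,10-trimethylundeca-2,9-dienedioate, via 4-hydroxy-4-methylheptanedial 6 (not isolated)
Conditions: O3, CH2Cl2, −78 °C; PPh3 (2.2 equiv), −78 °C → rt; evaporate; 5, toluene, 60 °C
Reagents that add atoms: ozone, [O-][O+]=O (gives the aldehyde oxygens of 6)
Why: Ozonolysis followed by Wittig olefination with a stabilized α-methyl ylide installs both (E)-trisubstituted enoates at once (E:Z above 20:1), the lactol form of 6 opening under the reaction conditions.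

Step 3
Reactants: 7 dimethyl (2E,9E)-6-hydroxy-2,6,10-trimethylundeca-2,9-dienedioate
Product: 8 dimethyl (2E,9E)-6-hydroperoxy-2,6,10-trimethylundeca-2,9-dienedioate
Conditions: 50% aq. H2O2 (excess), cat. H2SO4, Et2O, 0 °C → rt
Reagents that add atoms: hydrogen peroxide, OO
Why: Acid-catalysed SN1 perhydrolysis of a tertiary alcohol; the electron-poor enoates do not take part in cation–olefin cyclization, and nothing stereochemical is at stake because 8 is still achiral.

Step 4
Reactants: 8 dimethyl (2E,9E)-6-hydroperoxy-2,6,10-trimethylundeca-2,9-dienedioate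
Product: 9 methyl (2R)-2-[(3R,6R)-6-[(3E)-5-methoxy-4-methyl-5-oxopent-3-en-1-yl]-6-methyl-1,2-dioxan-3-yl]propanoate
Conditions: chiral thiourea–iminophosphorane (BIMP) organocatalyst (10 mol %; one enantiomer, chosen for the enoate face that gives 9; tert-leucine-derived thiourea, P(C6H4-4-OMe)3-derived iminophosphorane, phosphine-free), toluene, −20 °C
Reagents that add atoms: none
Why: Proposed new method: a catalytic desymmetrizing intramolecular peroxy-Michael (6-exo-trig) cyclization, in which the superbasic iminophosphorane deprotonates the OOH to a chiral aminophosphonium peroxide ion pair while the thiourea binds one enoate carbonyl; oxygen attacks C3 through a chair with the enoate equatorial, the catalyst selecting the enoate face (C3 = R) and, because it is hydrogen-bonded to the peroxide oxygens next to the prochiral carbon, which enantiotopic arm closes (C6 = R, methyl equatorial, spare arm axial, i.e. 3,6-cis); the aminophosphonium N–H then protonates the ester enolate on the face it occupies (syn addition to the E-alkene, giving 2,3-anti, C2 = R); the closest known reactions are BIMP-catalysed enantioselective intramolecular oxa-Michael additions of alcohols to α,β-unsaturated esters and the achiral Et2NH/CF3CH2OH peroxy-Michael closure of hydroperoxy enoates to 1,2-dioxanes.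

Step 5
Reactants: 9 methyl (2R)-2-[(3R,6R)-6-[(3E)-5-methoxy-4-methyl-5-oxopent-3-en-1-yl]-6-methyl-1,2-dioxan-3-yl]propanoate
Product: 10 (2S)-2-[(3R,6R)-6-[(3E)-5-hydroxy-4-methylpent-3-en-1-yl]-6-methyl-1,2-dioxan-3-yl]propan-1-ol
Conditions: i-Bu2AlH (5 equiv), CH2Cl2, −78 °C; aq. KNaC4H4O6 (potassium sodium tartrate)
Reagents that add atoms: none
Why: Hydride reduction of both esters (1,2-reduction of the enoate) at a temperature where a hindered dialkyl peroxide is inert to i-Bu2AlH; C2 is unchanged in space (the descriptor becomes S only through CIP priorities) and can no longer epimerize.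

Step 6
Reactants: 10 (2S)-2-[(3R,6R)-6-[(3E)-5-hydroxy-4-methylpent-3-en-1-yl]-6-methyl-1,2-dioxan-3-yl]propan-1-ol
Product: 11 (2S)-2-[(3R,6R)-6-[(3E)-5-bromo-4-methylpent-3-en-1-yl]-6-methyl-1,2-dioxan-3-yl]propan-1-ol
Conditions: N-bromosuccinimide, Me2S, CH2Cl2, −30 → 0 °C
Reagents that add atoms: N-bromosuccinimide, O=C1CCC(=O)N1Br
Why: Corey–Kim halogenation: only the allylic alkoxysulfonium ion is displaced by bromide (no allylic transposition), while the saturated primary alcohol is returned unchanged on work-up.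

Step 7
Reactants: 11 (2S)-2-[(3R,6R)-6-[(3E)-5-bromo-4-methylpent-3-en-1-yl]-6-methyl-1,2-dioxan-3-yl]propan-1-ol
Product: 12 [(2E)-5-[(3R,6R)-6-[(2S)-1-hydroxypropan-2-yl]-3-methyl-1,2-dioxan-3-yl]-2-methylpent-2-en-1-yl](triphenyl)phosphonium bromide
Conditions: PPh3 (1.05 equiv), MeCN, rt
Reagents that add atoms: triphenylphosphine, c1ccc(cc1)P(c1ccccc1)c1ccccc1
Why: SN2 quaternization of a primary allylic bromide, fast at room temperature where PPh3 does not deoxygenate the hindered 1,2-dioxane.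

Step 8
Reactants: 13 β-cyclocitral (2,6,6-trimethylcyclohex-1-ene-1-carbaldehyde)
Product: 14 β-cyclogeraniol, (2,6,6-trimethylcyclohex-1-en-1-yl)methanol
Conditions: NaBH4, MeOH, 0 °C
Reagents that add atoms: none
Why: Simple 1,2-hydride reduction of the hindered enal gives the allylic alcohol needed to direct the epoxidation.

Step 9
Reactants: 14 β-cyclogeraniol
Product: 15 [(1R,6R)-2,2,6-trimethyl-7-oxabicyclo[4.1.0]heptan-1-yl]methanol
Conditions: Ti(OiPr)4 (10 mol %), D-(−)-diethyl tartrate (12 mol %), t-BuOOH, 4 Å molecular sieves, CH2Cl2, −20 °C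
Reagents that add atoms: tert-butyl hydroperoxide, CC(C)(C)OO
Why: Sharpless asymmetric epoxidation of the tetrasubstituted allylic alcohol; the D-(−)-tartrate complex delivers oxygen to the face that gives the (1R,6R) oxirane (both oxirane centres, the first stereocentres of fragment 2, are set by the catalyst; the cis fusion is fixed by the ring).

Step 10
Reactants: 15 [(1R,6R)-2,2,6-trimethyl-7-oxabicyclo[4.1.0]heptan-1-yl]methanol
Product: 16 (1S,6R)-2,2,6-trimethyl-7-oxabicyclo[4.1.0]heptane-1-carbaldehyde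
Conditions: Dess–Martin periodinane, pyridine, CH2Cl2, 0 °C → rt
Reagents that add atoms: none
Why: Buffered hypervalent-iodine oxidation to a non-enolizable epoxy aldehyde, so neither oxirane centre can be disturbed (the C1 descriptor changes to S by CIP priority only).

Step 11
Reactants: 12 the phosphonium bromide; 16 (1S,6R)-2,2,6-trimethyl-7-oxabicyclo[4.1.0]heptane-1-carbaldehyde
Product: 18 (2S)-2-[(3R,6R)-6-methyl-6-[(3E,5E)-4-methyl-6-[(1S,6R)-2,2,6-trimethyl-7-oxabicyclo[4.1.0]heptan-1-yl]hexa-3,5-dien-1-yl]-1,2-dioxan-3-yl]propan-1-ol, via phosphonium ylide 17 (not isolated)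
Conditions: NaN(SiMe3)2 (2.05 equiv), THF, −78 °C; then 16, −78 → 0 °C
Reagents that add atoms: none
Why: Wittig olefination of a semi-stabilized allylic ylide (second equivalent of base covers the free OH) with the non-enolizable aldehyde forms C11=C12 without touching any stereocentre; the 5Z isomer that accompanies the drawn 5E isomer is carried on because step 12 saturates this bond.

Step 12
Reactants: 18 the diene alcohol
Product: 19 (2S)-2-[(3R,6R)-6-methyl-6-[(3E)-4-methyl-6-[(1S,6R)-2,2,6-trimethyl-7-oxabicyclo[4.1.0]heptan-1-yl]hex-3-en-1-yl]-1,2-dioxan-3-yl]propan-1-ol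
Conditions: 2-nitrobenzenesulfonohydrazide, Et3N, CH2Cl2, rt, added in portions until 18 is consumed
Reagents that add atoms: none
Why: Diimide reduction (concerted syn transfer of H2) is governed by alkene substitution, so the 1,2-disubstituted C11=C12 bond of the diene is reduced well before the trisubstituted C9=C10 bond, and diimide leaves O–O and oxirane bonds intact.

Step 13
Reactants: 19 the alcohol
Product: 21 (2R)-2-[(3R,6R)-6-methyl-6-[(3E)-4-methyl-6-[(1S,6R)-2,2,6-trimethyl-7-oxabicyclo[4.1.0]heptan-1-yl]hex-3-en-1-yl]-1,2-dioxan-3-yl]propanoic acid, via aldehyde 20 (not isolated)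
Conditions: TEMPO (20 mol %), PhI(OAc)2 (2.5 equiv), MeCN/pH 7 phosphate buffer, 0 °C → rt
Reagents that add atoms: water, O
Why: Oxoammonium (TEMPO) oxidation of the primary alcohol through aldehyde 20 and its hydrate gives the acid under buffered conditions that spare the alkene, oxirane and peroxide, with C2 retained (R again by CIP).

## Compound list

1 | ethyl acetate | CCOC(C)=O | starting material
2 | but-3-en-1-ylmagnesium bromide | C=CCC[Mg]Br | starting material
3 | hex-5-en-2-one | CC(=O)CCC=C | intermediate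
4 | 5-methylnona-1,8-dien-5-ol | C=CCCC(C)(O)CCC=C | intermediate
5 | methyl 2-(triphenyl-λ5-phosphanylidene)propanoate | COC(=O)C(C)=P(c1ccccc1)(c1ccccc1)c1ccccc1 | starting material
6 | 4-hydroxy-4-methylheptanedial (in equilibrium with its five-membered lactol) | O=CCCC(C)(O)CCC=O | intermediate
7 | dimethyl (2E,9E)-6-hydroxy-2,6,10-trimethylundeca-2,9-dienedioate | COC(=O)/C(C)=C/CCC(C)(O)CC/C=C(\C)C(=O)OC | intermediate
8 | dimethyl (2E,9E)-6-hydroperoxy-2,6,10-trimethylundeca-2,9-dienedioate | COC(=O)/C(C)=C/CCC(C)(OO)CC/C=C(\C)C(=O)OC | intermediate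
9 | methyl (2R)-2-[(3R,6R)-6-[(3E)-5-methoxy-4-methyl-5-oxopent-3-en-1-yl]-6-methyl-1,2-dioxan-3-yl]propanoate | COC(=O)/C(C)=C/CC[C@]1(C)CC[C@H]([C@@H](C)C(=O)OC)OO1 | intermediate
10 | (2S)-2-[(3R,6R)-6-[(3E)-5-hydroxy-4-methylpent-3-en-1-yl]-6-methyl-1,2-dioxan-3-yl]propan-1-ol | OC/C(C)=C/CC[C@]1(C)CC[C@H]([C@@H](C)CO)OO1 | intermediate
11 | (2S)-2-[(3R,6R)-6-[(3E)-5-bromo-4-methylpent-3-en-1-yl]-6-methyl-1,2-dioxan-3-yl]propan-1-ol | BrC/C(C)=C/CC[C@]1(C)CC[C@H]([C@@H](C)CO)OO1 | intermediate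
12 | [(2E)-5-[(3R,6R)-6-[(2S)-1-hydroxypropan-2-yl]-3-methyl-1,2-dioxan-3-yl]-2-methylpent-2-en-1-yl](triphenyl)phosphonium bromide | [Br-].C(/C(C)=C/CC[C@]1(C)CC[C@H]([C@@H](C)CO)OO1)[P+](c2ccccc2)(c3ccccc3)c4ccccc4 | intermediate
13 | β-cyclocitral, 2,6,6-trimethylcyclohex-1-ene-1-carbaldehyde | O=CC1=C(C)CCCC1(C)C | starting material
14 | β-cyclogeraniol, (2,6,6-trimethylcyclohex-1-en-1-yl)methanol | OCC1=C(C)CCCC1(C)C | intermediate
15 | [(1R,6R)-2,2,6-trimethyl-7-oxabicyclo[4.1.0]heptan-1-yl]methanol | OC[C@@]12O[C@]1(C)CCCC2(C)C | intermediate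
16 | (1S,6R)-2,2,6-trimethyl-7-oxabicyclo[4.1.0]heptane-1-carbaldehyde | O=C[C@@]12O[C@]1(C)CCCC2(C)C | intermediate
17 | (2S)-2-[(3R,6R)-6-methyl-6-[(3E)-4-methyl-5-(triphenyl-λ5-phosphanylidene)pent-3-en-1-yl]-1,2-dioxan-3-yl]propan-1-ol (present as its sodium alkoxide) | C(/C(C)=C/CC[C@]1(C)CC[C@H]([C@@H](C)CO)OO1)=P(c2ccccc2)(c3ccccc3)c4ccccc4 | intermediate
18 | (2S)-2-[(3R,6R)-6-methyl-6-[(3E,5E)-4-methyl-6-[(1S,6R)-2,2,6-trimethyl-7-oxabicyclo[4.1.0]heptan-1-yl]hexa-3,5-dien-1-yl]-1,2-dioxan-3-yl]propan-1-ol | C/C(=C\CC[C@]1(C)CC[C@H]([C@@H](C)CO)OO1)/C=C/[C@@]12O[C@]1(C)CCCC2(C)C | intermediate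
19 | (2S)-2-[(3R,6R)-6-methyl-6-[(3E)-4-methyl-6-[(1S,6R)-2,2,6-trimethyl-7-oxabicyclo[4.1.0]heptan-1-yl]hex-3-en-1-yl]-1,2-dioxan-3-yl]propan-1-ol | C/C(=C\CC[C@]1(C)CC[C@H]([C@@H](C)CO)OO1)CC[C@@]12O[C@]1(C)CCCC2(C)C | intermediate
20 | (2R)-2-[(3R,6R)-6-methyl-6-[(3E)-4-methyl-6-[(1S,6R)-2,2,6-trimethyl-7-oxabicyclo[4.1.0]heptan-1-yl]hex-3-en-1-yl]-1,2-dioxan-3-yl]propanal | C/C(=C\CC[C@]1(C)CC[C@H]([C@@H](C)C=O)OO1)CC[C@@]12O[C@]1(C)CCCC2(C)C | intermediate
21 | (2R)-2-[(3R,6R)-6-methyl-6-[(3E)-4-methyl-6-[(1S,6R)-2,2,6-trimethyl-7-oxabicyclo[4.1.0]heptan-1-yl]hex-3-en-1-yl]-1,2-dioxan-3-yl]propanoic acid | C/C(=C\CC[C@]1(C)CC[C@H]([C@@H](C)C(=O)O)OO1)CC[C@@]12O[C@]1(C)CCCC2(C)C | target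

## Step count and risk

Total: 13 steps. Longest linear sequence: 10 steps (steps 1–7, then 11–13); fragment 2 takes 3 steps (8–10).

The three steps most likely to fail:

Step 4 (the proposed new cyclization). The risks are that the spare arm and the methyl group are sterically almost equal, so arm selection (C6) may be poor; that the enolate may be protonated from the wrong face (C2); and that the enolate may attack the O–O bond to give an epoxy ester instead. Fallback with known chemistry, from 8 back to 9: Et2NH in CF3CH2OH at rt, the established achiral amine-mediated peroxy-Michael closure, gives the dioxane diester as racemic diastereomers. The 2,3-anti/3,6-cis racemate is isolated on silica; it is 9 together with its mirror image, methyl (2S)-2-[(3S,6S)-6-[(3E)-5-methoxy-4-methyl-5-oxopent-3-en-1-yl]-6-methyl-1,2-dioxan-3-yl]propanoate F1. Preparative chromatography on a chiral polysaccharide phase removes F1 and returns 9, at the cost of yield.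

Step 11 (Wittig union). The risks are the strong base next to the peroxide, the hindered neopentylic aldehyde, and partial E/Z scrambling of C9=C10 in the allylic ylide. Fallback, from 11 back to 18, is a Julia–Kocienski olefination run in Barbier mode. Displacement of the bromide of 11 with 1-phenyl-1H-tetrazole-5-thiol and K2CO3 gives the sulfide (2S)-2-[(3R,6R)-6-methyl-6-[(3E)-4-methyl-5-[(1-phenyl-1H-tetrazol-5-yl)sulfanyl]pent-3-en-1-yl]-1,2-dioxan-3-yl]propan-1-ol F2. Oxidation with (NH4)6Mo7O24·4H2O and H2O2 gives the corresponding sulfone F3. KN(SiMe3)2 is then added to a mixture of F3 and 16 (DME, −60 °C), so base never accumulates beside the peroxide, and 18 is formed.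

Step 12 (chemoselective diimide reduction). The risk is that the C11=C12 bond sits next to the quaternary oxirane carbon and may not be reduced cleanly ahead of the trisubstituted C9=C10 bond. Fallback, from 10 back to 19, reverses the roles so that the only competitors are a tri- and a tetrasubstituted alkene:
- MnO2 in CH2Cl2 oxidizes only the allylic alcohol of 10 to the hydroxy enal (2S)-2-[(3R,6R)-6-methyl-6-[(3E)-4-methyl-5-oxopent-3-en-1-yl]-1,2-dioxan-3-yl]propan-1-ol F4.
- Alcohol 14 with PPh3·HBr gives [(2,6,6-trimethylcyclohex-1-en-1-yl)methyl](triphenyl)phosphonium bromide F5, which n-BuLi converts, before the peroxide is added, into the ylide [(2,6,6-trimethylcyclohex-1-en-1-yl)methylidene](triphenyl)-λ5-phosphane F6.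
- Wittig reaction of F6 with F4 gives the triene (2S)-2-[(3R,6R)-6-methyl-6-[(3E,5E)-4-methyl-6-(2,6,6-trimethylcyclohex-1-en-1-yl)hexa-3,5-dien-1-yl]-1,2-dioxan-3-yl]propan-1-ol F7.
- Diimide reduces its single disubstituted alkene with a wide margin to (2S)-2-[(3R,6R)-6-methyl-6-[(3E)-4-methyl-6-(2,6,6-trimethylcyclohex-1-en-1-yl)hex-3-en-1-yl]-1,2-dioxan-3-yl]propan-1-ol F8.
- mCPBA (1 equiv, NaHCO3, CH2Cl2, −20 °C) epoxidizes the most electron-rich, tetrasubstituted ring alkene to give 19 and its oxirane diastereomer (2S)-2-[(3R,6R)-6-methyl-6-[(3E)-4-methyl-6-[(1R,6S)-2,2,6-trimethyl-7-oxabicyclo[4.1.0]heptan-1-yl]hex-3-en-1-yl]-1,2-dioxan-3-yl]propan-1-ol F9, which is removed by HPLC.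

The price of this fallback is the loss of catalyst control over the oxirane, so about half the material is lost as F9.

## Further compounds

F1 | step 4 | methyl (2S)-2-[(3S,6S)-6-[(3E)-5-methoxy-4-methyl-5-oxopent-3-en-1-yl]-6-methyl-1,2-dioxan-3-yl]propanoate | COC(=O)/C(C)=C/CC[C@@]1(C)CC[C@@H]([C@H](C)C(=O)OC)OO1
F2 | step 11 | (2S)-2-[(3R,6R)-6-methyl-6-[(3E)-4-methyl-5-[(1-phenyl-1H-tetrazol-5-yl)sulfanyl]pent-3-en-1-yl]-1,2-dioxan-3-yl]propan-1-ol | c2ccccc2-n3nnnc3SC/C(C)=C/CC[C@]1(C)CC[C@H]([C@@H](C)CO)OO1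
F3 | step 11 | (2S)-2-[(3R,6R)-6-methyl-6-[(3E)-4-methyl-5-[(1-phenyl-1H-tetrazol-5-yl)sulfonyl]pent-3-en-1-yl]-1,2-dioxan-3-yl]propan-1-ol | c2ccccc2-n3nnnc3S(=O)(=O)C/C(C)=C/CC[C@]1(C)CC[C@H]([C@@H](C)CO)OO1
F4 | step 12 | (2S)-2-[(3R,6R)-6-methyl-6-[(3E)-4-methyl-5-oxopent-3-en-1-yl]-1,2-dioxan-3-yl]propan-1-ol | O=C/C(C)=C/CC[C@]1(C)CC[C@H]([C@@H](C)CO)OO1
F5 | step 12 | [(2,6,6-trimethylcyclohex-1-en-1-yl)methyl](triphenyl)phosphonium bromide | [Br-].CC1=C(C[P+](c2ccccc2)(c3ccccc3)c4ccccc4)C(C)(C)CCC1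
F6 | step 12 | [(2,6,6-trimethylcyclohex-1-en-1-yl)methylidene](triphenyl)-λ5-phosphane | CC1=C(C=P(c2ccccc2)(c3ccccc3)c4ccccc4)C(C)(C)CCC1
F7 | step 12 | (2S)-2-[(3R,6R)-6-methyl-6-[(3E,5E)-4-methyl-6-(2,6,6-trimethylcyclohex-1-en-1-yl)hexa-3,5-dien-1-yl]-1,2-dioxan-3-yl]propan-1-ol | C/C(=C\CC[C@]1(C)CC[C@H]([C@@H](C)CO)OO1)/C=C/C1=C(C)CCCC1(C)C
F8 | step 12 | (2S)-2-[(3R,6R)-6-methyl-6-[(3E)-4-methyl-6-(2,6,6-trimethylcyclohex-1-en-1-yl)hex-3-en-1-yl]-1,2-dioxan-3-yl]propan-1-ol | C/C(=C\CC[C@]1(C)CC[C@H]([C@@H](C)CO)OO1)CCC1=C(C)CCCC1(C)C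
F9 | step 12 | (2S)-2-[(3R,6R)-6-methyl-6-[(3E)-4-methyl-6-[(1R,6S)-2,2,6-trimethyl-7-oxabicyclo[4.1.0]heptan-1-yl]hex-3-en-1-yl]-1,2-dioxan-3-yl]propan-1-ol | C/C(=C\CC[C@]1(C)CC[C@H]([C@@H](C)CO)OO1)CC[C@]12O[C@@]1(C)CCCC2(C)C
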